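**Plan**
- The target is a catechin core carrying three 2,3-trans-3,4-trans fisetinidol units: unit M on catechin C6, unit T on C6 of unit M, and unit B on catechin C8.
- Each fisetinidol unit is cut the same way: 3-OH/4-H back to a C3=C4 alkene (hydroboration), the C3=C4 bond (metathesis), the O1–C2 bond (allylic etherification), and the C4–ring A bond to the neighbouring unit (aryl-metal addition to an acetophenone, then loss of water).
- Enabling feature: in unit M, C3 and C4 sit between the ether carbon C2 (bound to O1 and ring B) and C4, which carries ring A of unit M and ring A of catechin (through its C6). A C3=C4 bond therefore links an aryl 1-arylallyl ether to a 1,1-diarylethene, and ring C of unit M can be closed between these two alkenes with loss of ethene.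
- Forward order: perbenzylated 8-bromo-6-iodocatechin, then ring C of unit M on C6 (steps 9–13), iodination of unit M at C6, the two remaining acetophenone units added one after the other at C–I and C–Br (steps 16–17), rings C of units T and B closed side by side (steps 18–21), and hydrogenolysis last.
- Stereochemistry: catechin C2/C3 come from (+)-catechin; each fisetinidol C2 is set by iridium-catalysed allylic etherification (ligand control); C3 and C4 follow from hydroboration on the face away from the C2 aryl group (substrate control).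

Key step: step 12

Notation: Bn = benzyl; MOM = methoxymethyl; Ar = 3,4-bis(benzyloxy)phenyl; PBC = penta-O-benzylcatechin, (2R,3S)-3,5,7-tris(benzyloxy)-2-Ar-chromane; "8-bromo-PBC-6-yl" is this skeleton bonded through C6 with bromine on C8. Flavan numbering is used inside each unit; ring A is the benzo ring, ring B the 2-aryl ring, ring C the pyran ring. L = O,O′-(S)-1,1′-binaphthyl-2,2′-diyl N,N-bis[(S)-1-phenylethyl]phosphoramidite.

Assumption: the (Sa,S,S) antipode L is taken to give the (S) aryl 1-arylallyl ethers; if a first run shows the opposite sense, the mirror-image ligand is used and nothing else changes.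

**Step 1**
Reactants: 1 caffeic acid
Product: 2 benzyl (E)-3-[3,4-bis(benzyloxy)phenyl]prop-2-enoate
Conditions: BnBr (3.5 equiv), K2CO3, DMF, 60 °C
Reagents that add atoms: benzyl bromide, BrCc1ccccc1
Why: Williamson etherification of both phenols and O-alkylation of the carboxylate run together under carbonate base and leave the E alkene untouched.

**Step 2**
Reactants: 2 benzyl (E)-3-[3,4-bis(benzyloxy)phenyl]prop-2-enoate
Product: 3 (E)-3-[3,4-bis(benzyloxy)phenyl]prop-2-en-1-ol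
Conditions: i-Bu2AlH (2.2 equiv), CH2Cl2, −78 °C to 0 °C; aq. potassium sodium tartrate
Reagents that add atoms: none
Why: Aluminium hydride 1,2-reduction of an α,β-unsaturated ester gives the allylic alcohol without touching the alkene or the benzyl ethers.

**Step 3**
Reactants: 3 (E)-3-[3,4-bis(benzyloxy)phenyl]prop-2-en-1-ol
Product: 4 (E)-3-[3,4-bis(benzyloxy)phenyl]prop-2-en-1-yl methyl carbonate
Conditions: ClCO2Me, pyridine, CH2Cl2, 0 °C
Reagents that add atoms: methyl chloroformate, COC(=O)Cl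
Why: O-acylation of the primary allylic alcohol gives the linear carbonate that serves as the electrophile for iridium-catalysed allylic substitution.

**Step 4**
Reactants: 5 2,4-dihydroxyacetophenone
Product: 6 1-[4-(benzyloxy)-2-hydroxyphenyl]ethanone
Conditions: BnBr (1.05 equiv), K2CO3, acetone, reflux
Reagents that add atoms: benzyl bromide, BrCc1ccccc1
Why: Williamson etherification is selective for the 4-hydroxyl because the 2-hydroxyl is held in a hydrogen bond to the ketone.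

**Step 5**
Reactants: 6 1-[4-(benzyloxy)-2-hydroxyphenyl]ethanone
Product: 7 1-[4-(benzyloxy)-2-(methoxymethoxy)phenyl]ethanone
Conditions: MOMCl (1.5 equiv), i-Pr2NEt (2 equiv), CH2Cl2, 0 °C to 40 °C
Reagents that add atoms: chloromethyl methyl ether, COCCl
Why: Acetal protection of the remaining phenol gives a group that survives aryl-metal addition and is later removed by acid in the presence of benzyl ethers.

**Step 6**
Reactants: 8 (+)-catechin
Product: 9 penta-O-benzylcatechin (PBC), (2R,3S)-3,5,7-tris(benzyloxy)-2-[3,4-bis(benzyloxy)phenyl]chromane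
Conditions: BnBr (6 equiv), NaH (6 equiv), DMF, −10 °C to rt
Reagents that add atoms: benzyl bromide, BrCc1ccccc1
Why: Williamson etherification of the four phenols and the secondary alcohol, with the halide present before the base so that phenoxides are capped as they form and C2 is not epimerised.

**Step 7**
Reactants: 9 penta-O-benzylcatechin
Product: 10 8-bromo-penta-O-benzylcatechin
Conditions: NBS (1.0 equiv), CH2Cl2, −78 °C to 0 °C
Reagents that add atoms: N-bromosuccinimide, O=C1CCC(=O)N1Br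
Why: Electrophilic aromatic bromination of O-benzylated catechins occurs at C8 of the phloroglucinol-type ring A, a well-established regioselectivity.

**Step 8**
Reactants: 10 8-bromo-penta-O-benzylcatechin
Product: 11 8-bromo-6-iodo-penta-O-benzylcatechin
Conditions: NIS (1.1 equiv), CF3CO2H (0.1 equiv), CH2Cl2/MeCN, 0 °C to rt
Reagents that add atoms: N-iodosuccinimide, O=C1CCC(=O)N1I
Why: Electrophilic aromatic iodination takes the only free position of ring A (C6), which is activated by two ortho oxygens and one para oxygen, while the catechol-type ring B is far less nucleophilic.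

**Step 9**
Reactants: 11 8-bromo-6-iodo-penta-O-benzylcatechin; 7 1-[4-(benzyloxy)-2-(methoxymethoxy)phenyl]ethanone
Product: 13 1-[4-(benzyloxy)-2-(methoxymethoxy)phenyl]-1-(8-bromo-PBC-6-yl)ethanol (both carbinol epimers), via arylmagnesium chloride 12 (not isolated)
Conditions: i-PrMgCl·LiCl (1.1 equiv), THF, −30 °C; then 7 (1.5 equiv) premixed with LaCl3·2LiCl (1.0 equiv), −30 °C to 0 °C; aq. NH4Cl
Reagents that add atoms: none
Why: Iodine–magnesium exchange is much faster at C–I than at the flanked C–Br, and the LaCl3·2LiCl-promoted Grignard 1,2-addition to the methyl ketone suppresses enolisation; the new carbinol centre needs no control because step 10 removes it.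

**Step 10**
Reactants: 13 1-[4-(benzyloxy)-2-(methoxymethoxy)phenyl]-1-(8-bromo-PBC-6-yl)ethanol
Product: 15 5-(benzyloxy)-2-[1-(8-bromo-PBC-6-yl)ethenyl]phenol, via MOM-protected diarylethene 14 (not isolated)
Conditions: HCl (3 M aq, 5 equiv), THF/MeOH 2:1, 45 °C
Reagents that add atoms: none
Why: Acid-catalysed E1 dehydration of the doubly benzylic tertiary alcohol is followed in the same flask by methanolysis of the MOM acetal, and benzyl ethers, the aryl bromide and the catechin centres are inert to dilute HCl.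

**Step 11**
Reactants: 15 5-(benzyloxy)-2-[1-(8-bromo-PBC-6-yl)ethenyl]phenol; 4 (E)-3-[3,4-bis(benzyloxy)phenyl]prop-2-en-1-yl methyl carbonate
Product: 16 8-bromo-6-{1-[4-(benzyloxy)-2-{[(1S)-1-Ar-prop-2-en-1-yl]oxy}phenyl]ethenyl}-PBC
Conditions: [Ir(cod)Cl]2 (2.5 mol %), L (5 mol %), pre-activated with n-PrNH2; 4 (1.3 equiv), K3PO4 (1.2 equiv), THF, 40 °C
Reagents that add atoms: none
Why: Iridium-catalysed asymmetric allylic etherification of an ortho-alkenyl phenol attacks the aryl-bearing allyl terminus to give the branched ether, and the cyclometalated phosphoramidite catalyst sets the (S) centre (the later C2 of unit M) independently of the remote catechin centres.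

**Step 12**
Reactants: 16 8-bromo-6-{1-[4-(benzyloxy)-2-{[(1S)-1-Ar-prop-2-en-1-yl]oxy}phenyl]ethenyl}-PBC
Product: 17 (2S)-7-(benzyloxy)-2-Ar-4-(8-bromo-PBC-6-yl)-2H-chromene
Conditions: second-generation Hoveyda–Grubbs catalyst RuCl2(=CH-C6H4-2-O-i-Pr)(H2IMes) (10 mol %), 2,6-dichloro-1,4-benzoquinone (20 mol %), toluene (0.005 M), 80 °C, argon sparge
Reagents that add atoms: none
Why: The ruthenium alkylidene forms at the monosubstituted vinyl group of the allyl ether, adds across the 1,1-diarylethene in a [2+2] step, and cycloreversion of the ruthenacyclobutane expels the methylidene as ethene and leaves the C3=C4 bond. The closest known reaction is ring-closing metathesis of ortho-alkenylaryl allyl ethers to 2H-chromenes, here at its hindered limit with a gem-diaryl alkene. The single ring formed is the six-membered pyran ring C of unit M, closed between C3 and C4 with both alkene carbons inside the ring and the cis double bond fixed by ring size. No stereocentre is created; C2 takes no part in the bond changes and is retained as long as ruthenium hydride migration of the allyl double bond is suppressed, which the benzoquinone additive and removal of ethene serve. The step needs ring closure to win over intermolecular metathesis, which the substrate secures: the diarylethene cannot dimerise, the vinyl group is flanked by a branched centre, the two alkenes are held ortho to each other, and the product is a conjugated trisubstituted chromene; benzyl ethers and the aryl bromide are inert.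

**Step 13**
Reactants: 17 (2S)-7-(benzyloxy)-2-Ar-4-(8-bromo-PBC-6-yl)-2H-chromene
Product: 19 (2R,3S,4S)-7-(benzyloxy)-2-Ar-4-(8-bromo-PBC-6-yl)chroman-3-ol (2,3-trans-3,4-trans), via C3 alkylborane 18 (not isolated)
Conditions: BH3·SMe2 (4 equiv), THF, 0 °C to 40 °C; then NaOH (3 M aq), H2O2 (30 %), 0 °C to rt
Reagents that add atoms: hydrogen peroxide, OO
Why: Brown hydroboration–oxidation adds boron to the less substituted C3 and hydrogen to the diaryl-substituted C4 in a syn fashion from the face away from the C2 aryl group, and oxidation with retention gives the 2,3-trans-3,4-trans alcohol, the outcome known for flav-3-enes.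

**Step 14**
Reactants: 19 (2R,3S,4S)-7-(benzyloxy)-2-Ar-4-(8-bromo-PBC-6-yl)chroman-3-ol
Product: 20 (2R,3S,4S)-3,7-bis(benzyloxy)-2-Ar-4-(8-bromo-PBC-6-yl)chromane
Conditions: NaH (2 equiv), BnBr (2 equiv), n-Bu4NI (0.1 equiv), DMF, 0 °C to rt
Reagents that add atoms: benzyl bromide, BrCc1ccccc1
Why: Williamson etherification caps the secondary alcohol so that no acidic proton on the flavan skeleton is carried into the organometallic steps.

**Step 15**
Reactants: 20 (2R,3S,4S)-3,7-bis(benzyloxy)-2-Ar-4-(8-bromo-PBC-6-yl)chromane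
Product: 21 (2R,3S,4S)-3,7-bis(benzyloxy)-6-iodo-2-Ar-4-(8-bromo-PBC-6-yl)chromane
Conditions: NIS (1.05 equiv), CF3CO2H (0.1 equiv), CH2Cl2/MeCN, −20 °C to 0 °C
Reagents that add atoms: N-iodosuccinimide, O=C1CCC(=O)N1I
Why: Electrophilic aromatic iodination goes to C6 of ring A of unit M (para to O1, ortho to the 7-benzyloxy group), the most activated and least hindered site, since the catechin ring A has no free position and the rings B are much less nucleophilic.

**Step 16**
Reactants: 21 (2R,3S,4S)-3,7-bis(benzyloxy)-6-iodo-2-Ar-4-(8-bromo-PBC-6-yl)chromane; 7 1-[4-(benzyloxy)-2-(methoxymethoxy)phenyl]ethanone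
Product: 23 mono-carbinol bearing a 1-[4-(benzyloxy)-2-(methoxymethoxy)phenyl]-1-hydroxyethyl group on C6 of unit M in place of iodine (catechin C8 bromine retained; carbinol epimers), via unit M arylmagnesium chloride 22 (not isolated)
Conditions: i-PrMgCl·LiCl (1.2 equiv), THF, −15 °C to rt; then 7 (1.5 equiv) premixed with LaCl3·2LiCl (1.0 equiv), −20 °C to 0 °C; aq. NH4Cl
Reagents that add atoms: none
Why: Iodine–magnesium exchange is far faster at the aryl iodide than at the electron-rich aryl bromide flanked by two ortho oxygens, so only C6 of unit M is metalated, and the LaCl3·2LiCl-promoted Grignard 1,2-addition of step 9 then forms the C4–aryl bond of unit T; the carbinol centre is removed in step 18.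

**Step 17**
Reactants: 23 mono-carbinol; 7 1-[4-(benzyloxy)-2-(methoxymethoxy)phenyl]ethanone
Product: 26 bis-carbinol bearing a second 1-[4-(benzyloxy)-2-(methoxymethoxy)phenyl]-1-hydroxyethyl group on catechin C8 in place of bromine (carbinol epimers), via lithium alkoxide aryllithium 24 (not isolated), via aryl dichlorocerium species 25 (not isolated)
Conditions: t-BuLi (3.3 equiv), THF, −78 °C; CeCl3 (anhydrous, 1.5 equiv), −78 °C; then 7 (2 equiv), −78 °C to −30 °C; aq. NH4Cl
Reagents that add atoms: none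
Why: The first equivalent of t-BuLi turns the tertiary alcohol into a spectator lithium alkoxide, two more effect bromine–lithium exchange at catechin C8, and transmetalation to the weakly basic organocerium reagent (Imamoto) allows 1,2-addition to the enolisable ketone, forming the C4–aryl bond of unit B with the carbinol centre again left uncontrolled.

**Step 18**
Reactants: 26 bis-carbinol
Product: 28 bis-phenol in which C6 of unit M and catechin C8 each carry a 1-[4-(benzyloxy)-2-hydroxyphenyl]ethenyl group, via bis(MOM ether) diene 27 (not isolated)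
Conditions: HCl (3 M aq, 10 equiv), THF/MeOH 2:1, 45 °C
Reagents that add atoms: none
Why: The same acid-catalysed E1 dehydration and MOM acetal cleavage as in step 10 act at both sites, and the 5-deoxy C4–aryl bond of unit M is stable to dilute acid.

**Step 19**
Reactants: 28 bis-phenol; 4 (E)-3-[3,4-bis(benzyloxy)phenyl]prop-2-en-1-yl methyl carbonate
Product: 29 bis[(1S)-1-Ar-prop-2-en-1-yl] ether of 28
Conditions: [Ir(cod)Cl]2 (5 mol %), L (10 mol %), pre-activated with n-PrNH2; 4 (3 equiv), K3PO4 (2.4 equiv), THF, 40 °C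
Reagents that add atoms: none
Why: The iridium-catalysed asymmetric allylic etherification of step 11 is repeated at both phenols, one molecule of 4 reacting at each, and catalyst control sets the two (S) centres (C2 of units T and B).

**Step 20**
Reactants: 29 bis[(1S)-1-Ar-prop-2-en-1-yl] ether of 28
Product: 30 bis(flav-3-ene) in which C6 of unit M and catechin C8 each carry a (2S)-7-(benzyloxy)-2-Ar-2H-chromen-4-yl group
Conditions: second-generation Hoveyda–Grubbs catalyst RuCl2(=CH-C6H4-2-O-i-Pr)(H2IMes) (2 × 10 mol %), 2,6-dichloro-1,4-benzoquinone (40 mol %), toluene (0.003 M), 80 °C, argon sparge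
Reagents that add atoms: none
Why: Twofold ring-closing metathesis of the kind used in step 12 closes rings C of units T and B, each by loading at a vinyl group and closure onto a 1,1-diarylethene with loss of ethene.

**Step 21**
Reactants: 30 bis(flav-3-ene)
Product: 32 pentadeca-O-benzyl tetramer with free 3-hydroxyls in units T and B (all three fisetinidol units 2R,3S,4S), via bis(alkylborane) 31 (not isolated)
Conditions: BH3·SMe2 (8 equiv), THF, 0 °C to 40 °C; then NaOH (3 M aq), H2O2 (30 %), 0 °C to rt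
Reagents that add atoms: hydrogen peroxide, OO
Why: Hydroboration–oxidation as in step 13 adds at each C3=C4 bond from the face away from its own C2 aryl group, so both new units become 2,3-trans-3,4-trans.

**Step 22**
Reactants: 32 pentadeca-O-benzyl tetramer
Product: 33 CNP0263622.1, fisetinidol-(4α→6)-fisetinidol-(4α→6)-catechin with a further fisetinidol-(4α→8) unit
Conditions: H2 (1 atm), Pd(OH)2/C (20 wt %), THF/MeOH/H2O, rt; Sephadex LH-20
Reagents that add atoms: none
Why: Catalytic hydrogenolysis cleaves all fifteen benzyl ethers, while the diarylmethine C4–aryl bonds and the pyran C2–O1 bonds of benzylated oligoflavans are not cleaved under these neutral conditions.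

**Compound list**
1 | caffeic acid | OC(=O)/C=C/c1ccc(O)c(O)c1 | starting material
2 | benzyl (E)-3-[3,4-bis(benzyloxy)phenyl]prop-2-enoate | O=C(OCc1ccccc1)/C=C/c1ccc(OCc2ccccc2)c(OCc2ccccc2)c1 | intermediate
3 | (E)-3-[3,4-bis(benzyloxy)phenyl]prop-2-en-1-ol | OC/C=C/c1ccc(OCc2ccccc2)c(OCc2ccccc2)c1 | intermediate
4 | (E)-3-[3,4-bis(benzyloxy)phenyl]prop-2-en-1-yl methyl carbonate | COC(=O)OC/C=C/c1ccc(OCc2ccccc2)c(OCc2ccccc2)c1 | intermediate
5 | 2,4-dihydroxyacetophenone | CC(=O)c1ccc(O)cc1O | starting material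
6 | 1-[4-(benzyloxy)-2-hydroxyphenyl]ethanone | CC(=O)c1ccc(OCc2ccccc2)cc1O | intermediate
7 | 1-[4-(benzyloxy)-2-(methoxymethoxy)phenyl]ethanone | CC(=O)c1ccc(OCc2ccccc2)cc1OCOC | intermediate
8 | (+)-catechin | Oc1cc(O)c2c(c1)O[C@H](c1ccc(O)c(O)c1)[C@@H](O)C2 | starting material
9 | penta-O-benzylcatechin (PBC), 2R,3S | c1c(OCc9ccccc9)c2c(cc1OCc9ccccc9)O[C@H](c8ccc(OCc9ccccc9)c(OCc9ccccc9)c8)[C@@H](OCc9ccccc9)C2 | intermediate
10 | 8-bromo-penta-O-benzylcatechin | c1c(OCc9ccccc9)c2c(c(Br)c1OCc9ccccc9)O[C@H](c8ccc(OCc9ccccc9)c(OCc9ccccc9)c8)[C@@H](OCc9ccccc9)C2 | intermediate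
11 | 8-bromo-6-iodo-penta-O-benzylcatechin | Ic1c(OCc9ccccc9)c2c(c(Br)c1OCc9ccccc9)O[C@H](c8ccc(OCc9ccccc9)c(OCc9ccccc9)c8)[C@@H](OCc9ccccc9)C2 | intermediate
12 | (8-bromo-PBC-6-yl)magnesium chloride | Cl[Mg]c1c(OCc9ccccc9)c2c(c(Br)c1OCc9ccccc9)O[C@H](c8ccc(OCc9ccccc9)c(OCc9ccccc9)c8)[C@@H](OCc9ccccc9)C2 | intermediate (not isolated)
13 | 1-[4-(benzyloxy)-2-(methoxymethoxy)phenyl]-1-(8-bromo-PBC-6-yl)ethanol, both carbinol epimers | CC(O)(c3ccc(OCc9ccccc9)cc3OCOC)c1c(OCc9ccccc9)c2c(c(Br)c1OCc9ccccc9)O[C@H](c8ccc(OCc9ccccc9)c(OCc9ccccc9)c8)[C@@H](OCc9ccccc9)C2 | intermediate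
14 | 8-bromo-6-{1-[4-(benzyloxy)-2-(methoxymethoxy)phenyl]ethenyl}-PBC | C=C(c3ccc(OCc9ccccc9)cc3OCOC)c1c(OCc9ccccc9)c2c(c(Br)c1OCc9ccccc9)O[C@H](c8ccc(OCc9ccccc9)c(OCc9ccccc9)c8)[C@@H](OCc9ccccc9)C2 | intermediate (not isolated)
15 | 5-(benzyloxy)-2-[1-(8-bromo-PBC-6-yl)ethenyl]phenol | C=C(c3ccc(OCc9ccccc9)cc3O)c1c(OCc9ccccc9)c2c(c(Br)c1OCc9ccccc9)O[C@H](c8ccc(OCc9ccccc9)c(OCc9ccccc9)c8)[C@@H](OCc9ccccc9)C2 | intermediate
16 | (1S)-1-Ar-prop-2-en-1-yl ether of 15 (metathesis precursor) | C=C(c3ccc(OCc9ccccc9)cc3O[C@H](c8ccc(OCc9ccccc9)c(OCc9ccccc9)c8)C=C)c1c(OCc9ccccc9)c2c(c(Br)c1OCc9ccccc9)O[C@H](c8ccc(OCc9ccccc9)c(OCc9ccccc9)c8)[C@@H](OCc9ccccc9)C2 | intermediate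
17 | (2S)-7-(benzyloxy)-2-Ar-4-(8-bromo-PBC-6-yl)-2H-chromene | c9ccccc9COc3ccc4c(c3)O[C@H](c8ccc(OCc9ccccc9)c(OCc9ccccc9)c8)C=C4c1c(OCc9ccccc9)c2c(c(Br)c1OCc9ccccc9)O[C@H](c8ccc(OCc9ccccc9)c(OCc9ccccc9)c8)[C@@H](OCc9ccccc9)C2 | intermediate
18 | C3 dihydroboryl analogue of 19 (BH2 in place of the 3-OH, same configuration) | c3cc4c(cc3OCc9ccccc9)O[C@H](c8ccc(OCc9ccccc9)c(OCc9ccccc9)c8)[C@@H](B)[C@@H]4c1c(OCc9ccccc9)c2c(c(Br)c1OCc9ccccc9)O[C@H](c8ccc(OCc9ccccc9)c(OCc9ccccc9)c8)[C@@H](OCc9ccccc9)C2 | intermediate (not isolated)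
19 | (2R,3S,4S)-7-(benzyloxy)-2-Ar-4-(8-bromo-PBC-6-yl)chroman-3-ol | c3cc4c(cc3OCc9ccccc9)O[C@H](c8ccc(OCc9ccccc9)c(OCc9ccccc9)c8)[C@@H](O)[C@@H]4c1c(OCc9ccccc9)c2c(c(Br)c1OCc9ccccc9)O[C@H](c8ccc(OCc9ccccc9)c(OCc9ccccc9)c8)[C@@H](OCc9ccccc9)C2 | intermediate
20 | (2R,3S,4S)-3,7-bis(benzyloxy)-2-Ar-4-(8-bromo-PBC-6-yl)chromane | c3cc4c(cc3OCc9ccccc9)O[C@H](c8ccc(OCc9ccccc9)c(OCc9ccccc9)c8)[C@@H](OCc9ccccc9)[C@@H]4c1c(OCc9ccccc9)c2c(c(Br)c1OCc9ccccc9)O[C@H](c8ccc(OCc9ccccc9)c(OCc9ccccc9)c8)[C@@H](OCc9ccccc9)C2 | intermediate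
21 | 6-iodo derivative of 20 (iodine on ring A of unit M) | Ic3cc4c(cc3OCc9ccccc9)O[C@H](c8ccc(OCc9ccccc9)c(OCc9ccccc9)c8)[C@@H](OCc9ccccc9)[C@@H]4c1c(OCc9ccccc9)c2c(c(Br)c1OCc9ccccc9)O[C@H](c8ccc(OCc9ccccc9)c(OCc9ccccc9)c8)[C@@H](OCc9ccccc9)C2 | intermediate
22 | arylmagnesium chloride from 21 (MgCl on C6 of unit M, bromine kept on catechin C8) | Cl[Mg]c3cc4c(cc3OCc9ccccc9)O[C@H](c8ccc(OCc9ccccc9)c(OCc9ccccc9)c8)[C@@H](OCc9ccccc9)[C@@H]4c1c(OCc9ccccc9)c2c(c(Br)c1OCc9ccccc9)O[C@H](c8ccc(OCc9ccccc9)c(OCc9ccccc9)c8)[C@@H](OCc9ccccc9)C2 | intermediate (not isolated)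
23 | mono-carbinol: 1-[4-(benzyloxy)-2-(methoxymethoxy)phenyl]-1-hydroxyethyl group on C6 of unit M, bromine on catechin C8, carbinol epimers | CC(O)(c5ccc(OCc9ccccc9)cc5OCOC)c3cc4c(cc3OCc9ccccc9)O[C@H](c8ccc(OCc9ccccc9)c(OCc9ccccc9)c8)[C@@H](OCc9ccccc9)[C@@H]4c1c(OCc9ccccc9)c2c(c(Br)c1OCc9ccccc9)O[C@H](c8ccc(OCc9ccccc9)c(OCc9ccccc9)c8)[C@@H](OCc9ccccc9)C2 | intermediate
24 | lithium alkoxide of 23 with lithium in place of the C8 bromine | CC(O[Li])(c5ccc(OCc9ccccc9)cc5OCOC)c3cc4c(cc3OCc9ccccc9)O[C@H](c8ccc(OCc9ccccc9)c(OCc9ccccc9)c8)[C@@H](OCc9ccccc9)[C@@H]4c1c(OCc9ccccc9)c2c(c([Li])c1OCc9ccccc9)O[C@H](c8ccc(OCc9ccccc9)c(OCc9ccccc9)c8)[C@@H](OCc9ccccc9)C2 | intermediate (not isolated)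
25 | lithium alkoxide of 23 with a dichlorocerium group in place of the C8 bromine | CC(O[Li])(c5ccc(OCc9ccccc9)cc5OCOC)c3cc4c(cc3OCc9ccccc9)O[C@H](c8ccc(OCc9ccccc9)c(OCc9ccccc9)c8)[C@@H](OCc9ccccc9)[C@@H]4c1c(OCc9ccccc9)c2c(c([Ce](Cl)Cl)c1OCc9ccccc9)O[C@H](c8ccc(OCc9ccccc9)c(OCc9ccccc9)c8)[C@@H](OCc9ccccc9)C2 | intermediate (not isolated)
26 | bis-carbinol: 1-[4-(benzyloxy)-2-(methoxymethoxy)phenyl]-1-hydroxyethyl groups on C6 of unit M and on catechin C8, carbinol epimers | CC(O)(c5ccc(OCc9ccccc9)cc5OCOC)c3cc4c(cc3OCc9ccccc9)O[C@H](c8ccc(OCc9ccccc9)c(OCc9ccccc9)c8)[C@@H](OCc9ccccc9)[C@@H]4c1c(OCc9ccccc9)c2c(c(C(C)(O)c7ccc(OCc9ccccc9)cc7OCOC)c1OCc9ccccc9)O[C@H](c8ccc(OCc9ccccc9)c(OCc9ccccc9)c8)[C@@H](OCc9ccccc9)C2 | intermediate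
27 | bis(MOM ether) diene: 1-[4-(benzyloxy)-2-(methoxymethoxy)phenyl]ethenyl groups at the same two carbons | C=C(c5ccc(OCc9ccccc9)cc5OCOC)c3cc4c(cc3OCc9ccccc9)O[C@H](c8ccc(OCc9ccccc9)c(OCc9ccccc9)c8)[C@@H](OCc9ccccc9)[C@@H]4c1c(OCc9ccccc9)c2c(c(C(=C)c7ccc(OCc9ccccc9)cc7OCOC)c1OCc9ccccc9)O[C@H](c8ccc(OCc9ccccc9)c(OCc9ccccc9)c8)[C@@H](OCc9ccccc9)C2 | intermediate (not isolated)
28 | bis-phenol: 1-[4-(benzyloxy)-2-hydroxyphenyl]ethenyl groups at the same two carbons | C=C(c5ccc(OCc9ccccc9)cc5O)c3cc4c(cc3OCc9ccccc9)O[C@H](c8ccc(OCc9ccccc9)c(OCc9ccccc9)c8)[C@@H](OCc9ccccc9)[C@@H]4c1c(OCc9ccccc9)c2c(c(C(=C)c7ccc(OCc9ccccc9)cc7O)c1OCc9ccccc9)O[C@H](c8ccc(OCc9ccccc9)c(OCc9ccccc9)c8)[C@@H](OCc9ccccc9)C2 | intermediate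
29 | bis[(1S)-1-Ar-prop-2-en-1-yl] ether of 28 | C=C(c5ccc(OCc9ccccc9)cc5O[C@H](c8ccc(OCc9ccccc9)c(OCc9ccccc9)c8)C=C)c3cc4c(cc3OCc9ccccc9)O[C@H](c8ccc(OCc9ccccc9)c(OCc9ccccc9)c8)[C@@H](OCc9ccccc9)[C@@H]4c1c(OCc9ccccc9)c2c(c(C(=C)c7ccc(OCc9ccccc9)cc7O[C@H](c8ccc(OCc9ccccc9)c(OCc9ccccc9)c8)C=C)c1OCc9ccccc9)O[C@H](c8ccc(OCc9ccccc9)c(OCc9ccccc9)c8)[C@@H](OCc9ccccc9)C2 | intermediate
30 | bis(flav-3-ene): (2S)-7-(benzyloxy)-2-Ar-2H-chromen-4-yl groups on C6 of unit M (unit T) and on catechin C8 (unit B) | c9ccccc9COc5ccc6c(c5)O[C@H](c8ccc(OCc9ccccc9)c(OCc9ccccc9)c8)C=C6c3cc4c(cc3OCc9ccccc9)O[C@H](c8ccc(OCc9ccccc9)c(OCc9ccccc9)c8)[C@@H](OCc9ccccc9)[C@@H]4c1c(OCc9ccccc9)c2c(c(C7=C[C@@H](c8ccc(OCc9ccccc9)c(OCc9ccccc9)c8)Oc6cc(OCc9ccccc9)ccc67)c1OCc9ccccc9)O[C@H](c8ccc(OCc9ccccc9)c(OCc9ccccc9)c8)[C@@H](OCc9ccccc9)C2 | intermediate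
31 | bis(alkylborane): BH2 on C3 of units T and B, configuration as in 32 | c9ccccc9COc5ccc6c(c5)O[C@H](c8ccc(OCc9ccccc9)c(OCc9ccccc9)c8)[C@@H](B)[C@@H]6c3cc4c(cc3OCc9ccccc9)O[C@H](c8ccc(OCc9ccccc9)c(OCc9ccccc9)c8)[C@@H](OCc9ccccc9)[C@@H]4c1c(OCc9ccccc9)c2c(c([C@@H]7c6ccc(OCc9ccccc9)cc6O[C@H](c8ccc(OCc9ccccc9)c(OCc9ccccc9)c8)[C@H]7B)c1OCc9ccccc9)O[C@H](c8ccc(OCc9ccccc9)c(OCc9ccccc9)c8)[C@@H](OCc9ccccc9)C2 | intermediate (not isolated)
32 | pentadeca-O-benzyl tetramer: units T and B are (2R,3S,4S)-7-(benzyloxy)-2-Ar-3-hydroxychroman-4-yl, unit M is (2R,3S,4S) with 3-OBn, catechin 2R,3S | c9ccccc9COc5ccc6c(c5)O[C@H](c8ccc(OCc9ccccc9)c(OCc9ccccc9)c8)[C@@H](O)[C@@H]6c3cc4c(cc3OCc9ccccc9)O[C@H](c8ccc(OCc9ccccc9)c(OCc9ccccc9)c8)[C@@H](OCc9ccccc9)[C@@H]4c1c(OCc9ccccc9)c2c(c([C@@H]7c6ccc(OCc9ccccc9)cc6O[C@H](c8ccc(OCc9ccccc9)c(OCc9ccccc9)c8)[C@H]7O)c1OCc9ccccc9)O[C@H](c8ccc(OCc9ccccc9)c(OCc9ccccc9)c8)[C@@H](OCc9ccccc9)C2 | intermediate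
33 | CNP0263622.1: catechin (2R,3S) bearing fisetinidol-(4α→6)-fisetinidol-(4α→6) on C6 and fisetinidol-(4α→8) on C8; every fisetinidol unit 2R,3S with the C4 aryl trans to the 3-OH | Oc1ccc2c(c1)O[C@H](c1ccc(O)c(O)c1)[C@@H](O)[C@@H]2c1cc2c(cc1O)O[C@H](c1ccc(O)c(O)c1)[C@@H](O)[C@@H]2c1c(O)c2c(c([C@@H]3c4ccc(O)cc4O[C@H](c4ccc(O)c(O)c4)[C@H]3O)c1O)O[C@H](c1ccc(O)c(O)c1)[C@@H](O)C2 | target

**Totals**
Total step count: 22 (steps 1–3 make carbonate 4, steps 4–5 make ketone 7, steps 6–22 are the main line).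
Longest linear sequence: 17 steps, from 8 to 33 (steps 6–22).

**Steps most likely to fail**

1. Step 12 (and its twofold repeat, step 20). The alkylidene formed at the allyl ether end may fail to add to the shielded gem-diaryl alkene. That leaves time for ruthenium hydride species to move the allyl double bond towards the ether oxygen, which erases C2, or for the ether ends to couple with each other. The fallback leaves the route at 11 (through its Grignard reagent 12) and returns at 17; it takes ring C ready-made instead of closing it by metathesis. Commercial 7-hydroxychromone is benzylated (BnBr, K2CO3, DMF) to 7-(benzyloxy)-4H-chromen-4-one F1. Pd(OCOCF3)2 with the t-BuPyOx antipode that leads to the 2S product catalyses conjugate addition of 3,4-bis(benzyloxy)phenylboronic acid to F1 and should give (2S)-7-(benzyloxy)-2-[3,4-bis(benzyloxy)phenyl]chroman-4-one F2. Grignard reagent 12, with LaCl3·2LiCl in THF at −30 °C, adds to the C4 carbonyl of F2 to give (2S)-7-(benzyloxy)-2-Ar-4-(8-bromo-PBC-6-yl)chroman-4-ol F3 as a pair of C4 epimers. Burgess reagent in toluene at 50 °C then removes water across C3–C4 and gives 17.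

2. Step 17. Incomplete bromine–lithium exchange at the flanked catechin C8 beside the lithium alkoxide, benzylic metalation by the excess t-BuLi, or proton transfer from the acetyl group to the hindered aryl metal would leave C8 as C–H and end the sequence. The fallback leaves the route at 21 and returns at 27, which the acid treatment of step 18 converts to 28; it forms both diarylethenes by Barluenga cross-coupling instead of carbonyl addition and so replaces steps 16 and 17 together. Ketone 7 is condensed with p-toluenesulfonyl hydrazide in methanol to 1-[4-(benzyloxy)-2-(methoxymethoxy)phenyl]ethanone N-tosylhydrazone F4. Compound 21 and F4 (2.5 equiv) are heated with Pd2(dba)3, XPhos and LiOt-Bu in 1,4-dioxane at 90 °C; oxidative addition of zerovalent palladium at C–I and C–Br, carbene migratory insertion and β-hydride elimination should give 27 directly.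

3. Step 19. Slow attack of two ortho-encumbered phenoxides could let the linear ether compete or erode catalyst control at one site, giving diastereomers that are hard to separate at this size. The fallback leaves the route at 6 and at 21 and returns at 29; it sets the ether stereocentre on a small fragment before the fragments are joined. Phenol 6 is etherified with carbonate 4 under the conditions of step 11 to give 1-[4-(benzyloxy)-2-{[(1S)-1-Ar-prop-2-en-1-yl]oxy}phenyl]ethanone F5, which can be brought to a single enantiomer on small scale. Compound 21 is treated with t-BuLi (4.4 equiv) in THF at −78 °C to give the dilithio species F6 (lithium on C6 of unit M and on catechin C8), and anhydrous CeCl3 converts it to the bis(dichlorocerium) species F7. Twofold addition of F7 to F5 gives the bis-carbinol F8 (carbinol epimers), which already carries both allyl ethers. Burgess reagent in toluene at 50 °C dehydrates both carbinols and gives 29.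

**Further compounds**
F1 | step 12 | 7-(benzyloxy)-4H-chromen-4-one | O=c1ccoc2cc(OCc3ccccc3)ccc12
F2 | step 12 | (2S)-7-(benzyloxy)-2-[3,4-bis(benzyloxy)phenyl]chroman-4-one | O=C1C[C@@H](c2ccc(OCc3ccccc3)c(OCc3ccccc3)c2)Oc2cc(OCc3ccccc3)ccc12
F3 | step 12 | (2S)-7-(benzyloxy)-2-Ar-4-(8-bromo-PBC-6-yl)chroman-4-ol, C4 epimers | OC4(C[C@@H](c8ccc(OCc9ccccc9)c(OCc9ccccc9)c8)Oc3cc(OCc9ccccc9)ccc34)c1c(OCc9ccccc9)c2c(c(Br)c1OCc9ccccc9)O[C@H](c8ccc(OCc9ccccc9)c(OCc9ccccc9)c8)[C@@H](OCc9ccccc9)C2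
F4 | step 17 | 1-[4-(benzyloxy)-2-(methoxymethoxy)phenyl]ethanone N-tosylhydrazone | COCOc1cc(OCc2ccccc2)ccc1C(C)=NNS(=O)(=O)c1ccc(C)cc1
F5 | step 19 | 1-[4-(benzyloxy)-2-{[(1S)-1-(3,4-bis(benzyloxy)phenyl)prop-2-en-1-yl]oxy}phenyl]ethanone | CC(=O)c1ccc(OCc2ccccc2)cc1O[C@H](c1ccc(OCc2ccccc2)c(OCc2ccccc2)c1)C=C
F6 | step 19 | dilithio species from 21 (lithium on C6 of unit M and on catechin C8) | [Li]c3cc4c(cc3OCc9ccccc9)O[C@H](c8ccc(OCc9ccccc9)c(OCc9ccccc9)c8)[C@@H](OCc9ccccc9)[C@@H]4c1c(OCc9ccccc9)c2c(c([Li])c1OCc9ccccc9)O[C@H](c8ccc(OCc9ccccc9)c(OCc9ccccc9)c8)[C@@H](OCc9ccccc9)C2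
F7 | step 19 | bis(dichlorocerium) species at the same two carbons | Cl[Ce](Cl)c3cc4c(cc3OCc9ccccc9)O[C@H](c8ccc(OCc9ccccc9)c(OCc9ccccc9)c8)[C@@H](OCc9ccccc9)[C@@H]4c1c(OCc9ccccc9)c2c(c([Ce](Cl)Cl)c1OCc9ccccc9)O[C@H](c8ccc(OCc9ccccc9)c(OCc9ccccc9)c8)[C@@H](OCc9ccccc9)C2
F8 | step 19 | bis-carbinol carrying 1-hydroxy-1-[4-(benzyloxy)-2-{[(1S)-1-Ar-prop-2-en-1-yl]oxy}phenyl]ethyl groups on C6 of unit M and on catechin C8, carbinol epimers | CC(O)(c5ccc(OCc9ccccc9)cc5O[C@H](c8ccc(OCc9ccccc9)c(OCc9ccccc9)c8)C=C)c3cc4c(cc3OCc9ccccc9)O[C@H](c8ccc(OCc9ccccc9)c(OCc9ccccc9)c8)[C@@H](OCc9ccccc9)[C@@H]4c1c(OCc9ccccc9)c2c(c(C(C)(O)c7ccc(OCc9ccccc9)cc7O[C@H](c8ccc(OCc9ccccc9)c(OCc9ccccc9)c8)C=C)c1OCc9ccccc9)O[C@H](c8ccc(OCc9ccccc9)c(OCc9ccccc9)c8)[C@@H](OCc9ccccc9)C2
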